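**Retrosynthetic overview**
1. Both esters are removed to a C7-hydroxy C9-ketone (Evans–Tishchenko relay between O7 and O9), and the C2=C3 alkene is traced back to the saturated C1 ketone (Saegusa–Ito).
2. Ring B (cyclobutane C4–C5–C11–C10) is opened at C4–C10. The forward step is displacement of a C4 sulfonate by C10 of the C9-ketone enolate in a cis-fused six–seven bicycle.
3. The strategy rests on this feature: C1 and C7 are both carbonyl-level carbons and stand 1,5 through C11–C5–C6. Because C6 is quaternary, no Michael route exists. This pattern is the retron of an enol–alkene [2+2] photoadduct opened by retro-aldol cleavage (de Mayo).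
4. Ring A (C1–C5, C11) and ring C (C5–C11, seven-membered) therefore both come from the benzyl enol carbonate of a 2-acylcyclopentanone. C5–C11 and C6–C7 are made and C7–C11 is broken.
5. Ring order: cyclopentane (bought), then ring A with the photoadduct, then ring C by two-carbon enlargement, then ring B last. The pieces are (R)-4-silyloxycyclopentenone, Me2CuLi and an aldehyde made by syn-crotylation of 3-methylbut-2-enal.

Key step: step 8

Remark on the chemistry: atoms carry longipinane numbers (C1 ketone, C2=C3, C6 gem-dimethyl, C7 tiglate, C9 senecioate, C10 methyl-bearing quaternary carbon). An oxygen is carried on C4 from the start because it steers the alkene face in step 8 and becomes the leaving group of step 18. O-acylation of diketone 15 is assumed to occur on the ring oxygen.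

**Step 1**
Reactants: 1 cis-but-2-ene; 2 3-methylbut-2-enal
Product: 7 (3S,4R)-3,6-dimethylhepta-1,5-dien-4-ol (3-Me/4-OH syn), via (Z)-crotylpotassium 3 (not isolated), via methoxyborate complex 4 (not isolated), via (Z)-crotylbis(isopinocampheyl)borane 5 (not isolated), via borinic ester 6 (not isolated)
Conditions: n-BuLi, KOtBu, THF, −78 to −45 °C; (+)-Ipc2BOMe, −78 °C; BF3·OEt2; 2, −78 °C; NaOH, H2O2
Reagents that add atoms: none
Why: Brown asymmetric crotylboration runs through a closed chair transition state, so the Z-crotyl geometry should give the syn C3/C4 pair, and the (+)-Ipc2B group (from (−)-α-pinene) should select the aldehyde face that gives 4R.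

**Step 2**
Reactants: 7 (3S,4R)-3,6-dimethylhepta-1,5-dien-4-ol
Product: 8 (3S,4R)-4-(4-methoxybenzyloxy)-3,6-dimethylhepta-1,5-diene
Conditions: NaH, PMBCl, Bu4NI (cat.), THF/DMF, 0 °C to rt
Reagents that add atoms: 4-methoxybenzyl chloride, COc1ccc(CCl)cc1
Why: Williamson etherification touches no stereocentre and installs a group that can later be removed oxidatively, without acid, base or fluoride.

**Step 3**
Reactants: 8 PMB ether
Product: 10 (3S,4R)-4-(4-methoxybenzyloxy)-3,6-dimethylhept-5-en-1-ol, via B-alkyl-9-BBN adduct 9 (not isolated)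
Conditions: 9-BBN, THF, 0 °C to rt; NaOH, H2O2
Reagents that add atoms: hydrogen peroxide, OO
Why: In this hydroboration–oxidation the bulky 9-BBN should take the monosubstituted alkene in preference to the trisubstituted one and place boron on the terminal carbon.

**Step 4**
Reactants: 10 primary alcohol
Product: 11 (3S,4R)-4-(4-methoxybenzyloxy)-3,6-dimethylhept-5-enal
Conditions: DMP, CH2Cl2, 0 °C to rt
Reagents that add atoms: none
Why: Dess–Martin oxidation stops at the aldehyde, and the nearest stereocentre (C3) is β to the carbonyl and cannot epimerise.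

**Step 5**
Reactants: 12 (R)-4-(tert-butyldimethylsilyloxy)cyclopent-2-en-1-one; 11 aldehyde
Product: 14 aldol adduct, 2,3-trans-3,4-trans-2-[1-hydroxy-4-(PMB-oxy)-3,6-dimethylhept-5-enyl]-3-methyl-4-(TBS-oxy)cyclopentanone (C1 carbinol epimers), via lithium enolate 13 (not isolated)
Conditions: MeLi, CuI, Et2O, −78 °C; 12; then 11, THF, −78 °C; aq NH4Cl
Reagents that add atoms: lithium dimethylcuprate (Me2CuLi), [Li+].C[Cu-]C
Why: Gilman conjugate addition anti to the C9 silyl ether sets C10, and the regiodefined C7=C11 enolate is trapped cold by aldol addition (three-component coupling), which avoids the O-acylation and the enolate equilibration with silanol loss that an acid chloride would invite.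

**Step 6**
Reactants: 14 aldol adduct
Product: 15 2-acyl-3-methyl-4-(TBS-oxy)cyclopentanone (enolised 1,3-diketone, C11 undefined)
Conditions: DMP, CH2Cl2, rt
Reagents that add atoms: none
Why: Dess–Martin oxidation of the β-hydroxy ketone is non-basic, so the β-silyloxy ketone should survive, and the C1 and C11 centres of 14 are erased.

**Step 7**
Reactants: 15 1,3-diketone
Product: 16 benzyl enol carbonate of 15 (C7–OCO2Bn, C7=C11, C1 ketone conjugated)
Conditions: BnOCOCl, pyridine, CH2Cl2, 0 °C
Reagents that add atoms: benzyl chloroformate, O=C(Cl)OCc1ccccc1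
Why: O-acylation of the enolised diketone under a weak base should occur on the more exposed ring oxygen, which fixes a single enol tautomer as the β-acyloxy enone chromophore; an exocyclic isomer would be removed by chromatography.

**Step 8**
Reactants: 16 benzyl enol carbonate
Product: 19 cis-fused six–seven 1,7-dione (4-OPMB, 9-OTBS, H5 and H11 on one face; 3-Me and 10-Me on the other; 6,6-dimethyl), via cyclobutane photoadduct 17 (not isolated), via C7 cyclobutanol 18 (not isolated)
Conditions: hν (medium-pressure Hg lamp, Pyrex), cyclohexane, rt; then H2 (1 atm), Pd/C, pyridine (0.5 equiv), EtOAc, rt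
Reagents that add atoms: none
Why: The excited (triplet) β-acyloxy enone C1(=O)–C11=C7 attacks the tethered C5=C6 alkene to give a 1,4-biradical that collapses to the cyclobutane C5–C6–C7–C11, which is the known intramolecular de Mayo reaction of an enol carbonate; hydrogenolysis then frees the C7 cyclobutanol, and this strained β-hydroxy ketone breaks C7–C11 by retro-aldol cleavage. Ring A (C1–C5, C11) closes in the straight 1,6-mode through C5–C11, whereas ring C is not cyclised but arises by enlargement of the cyclopentane when C5–C6 is inserted between C11 and C7. C5 is controlled by C4, because A(1,3) strain with the Z-methyl on C6 holds H4 in the alkene plane, so the tether reaches one alkene face only and O4 ends up cis to H5; this alkene face is matched with attack on the cyclopentene face anti to the adjacent C10 methyl. C11 is set afterwards by ketonisation of the C1 enol from the H5 side, opposite the quaternary C6, which should give the cis fusion and remains correctable while C1 is a ketone. Straight rather than crossed addition is needed and is secured by the four-atom tether, whose chair places 3-Me, O4 and C6 equatorial; chemoselective cleavage of the carbonate beside the PMB ether is secured by the pyridine-poisoned catalyst.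

**Step 9**
Reactants: 19 1,7-dione
Product: 20 C1 ethylene ketal of 19 (C7 ketone free)
Conditions: (TMSOCH2)2, TMSOTf (cat.), CH2Cl2, −78 °C
Reagents that add atoms: 1,2-bis(trimethylsilyloxy)ethane, C[Si](C)(C)OCCO[Si](C)(C)C
Why: TMSOTf-catalysed ketalisation with the bis-silyl glycol should select the cyclohexanone over the neopentyl C7 ketone, remove the C2 and C11 enolisation sites that would later give cyclopropanes with the C4 leaving group, and freeze the cis fusion.

**Step 10**
Reactants: 20 keto ketal
Product: 21 9-hydroxy C7-ketone (ketal and PMB ether retained)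
Conditions: HF·pyridine, pyridine, THF, 0 °C to rt
Reagents that add atoms: none
Why: Buffered fluoride desilylation is slightly acidic, so the C9 carbinol is freed without E1cB loss from the β-oxy ketone.

**Step 11**
Reactants: 21 β-hydroxy ketone
Product: 22 9-acetoxy-7-ol (O7 anti to O9, on the face opposite H5 and H11)
Conditions: MeCHO (excess), SmI2 (0.3 equiv), THF, −10 °C
Reagents that add atoms: acetaldehyde, CC=O
Why: In this Evans–Tishchenko reduction the hemiacetal on O9 delivers hydride inside a trivalent-samarium chelate to the O9 face of C7 (also the convex face), which sets C7 anti to C9 and leaves the two oxygens differentiated as acetate and free hydroxyl.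

**Step 12**
Reactants: 22 hydroxy acetate
Product: 23 7-OTBS 9-acetate
Conditions: TBSOTf, 2,6-lutidine, CH2Cl2, 0 °C
Reagents that add atoms: tert-butyldimethylsilyl triflate, CC(C)(C)[Si](C)(C)OS(=O)(=O)C(F)(F)F
Why: Silylation with the silyl triflate and a hindered pyridine base overcomes the neopentyl hindrance at C7 without touching the ketal or the ester.

**Step 13**
Reactants: 23 PMB ether
Product: 24 4-ol
Conditions: DDQ, CH2Cl2/pH 7 buffer, 0 °C
Reagents that add atoms: none
Why: Oxidative PMB cleavage (hydride abstraction from the electron-rich benzylic position) is neutral and spares the silyl ether, the acetate and the ketal.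

**Step 14**
Reactants: 24 4-ol
Product: 25 4-tosylate (equatorial, cis to H5, trans to C6 and C10)
Conditions: TsCl, DMAP (cat.), pyridine, 40 °C
Reagents that add atoms: 4-toluenesulfonyl chloride, Cc1ccc(cc1)S(=O)(=O)Cl
Why: Sulfonylation proceeds with retention at C4, and the resulting equatorial leaving group has no anti-periplanar hydrogen, so E2 loss is disfavoured.

**Step 15**
Reactants: 25 acetate
Product: 26 9-ol
Conditions: K2CO3 (cat.), MeOH, rt
Reagents that add atoms: none
Why: Base-catalysed transesterification frees O9, which lies on the face opposite C4 and therefore cannot displace the sulfonate.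

**Step 16**
Reactants: 26 9-ol
Product: 27 C9 ketone (7-OTBS, 4-OTs, C1 ketal)
Conditions: DMP, CH2Cl2, rt
Reagents that add atoms: none
Why: Dess–Martin oxidation is non-basic, so the β-silyloxy ketone is formed without elimination.

**Step 17**
Reactants: 27 ketone
Product: 28 tetrasubstituted trimethylsilyl enol ether C9(OTMS)=C10
Conditions: TMSOTf, Et3N, CH2Cl2, 0 °C to rt
Reagents that add atoms: trimethylsilyl triflate, C[Si](C)(C)OS(=O)(=O)C(F)(F)F
Why: Soft enolisation under equilibrating conditions should favour the more substituted enol ether (the C8 side is also crowded by the C7 silyl ether), which fixes the regiochemistry before any strong base is present and erases C10.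

**Step 18**
Reactants: 28 silyl enol ether
Product: 30 tricyclic C9 ketone (longipinane skeleton, 7-OTBS, C1 ketal; C4, C5, C7, C10, C11 as in the target), via potassium enolate 29 (not isolated)
Conditions: KOtBu (1.0 equiv), THF (high dilution), −20 °C to rt
Reagents that add atoms: none
Why: Alkoxide cleavage of the silyl enol ether releases the regiodefined enolate without a proton source, and C10 displaces the C4 tosylate with inversion (intramolecular enolate alkylation, 4-exo-tet, the closure known for cis-fused δ-sulfonyloxy ketones); the cis-fused frame lets axial C10 reach only the rear of the C4–O bond, which sets C4 and C10, and O-alkylation is excluded because O9 is trans to C11 on the ring double bond.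

**Step 19**
Reactants: 30 tricyclic ketone
Product: 31 7-hydroxylongipinane-1,9-dione
Conditions: 48% aq HF, MeCN, rt
Reagents that add atoms: water, O
Why: Acidic fluoride removes the hindered silyl ether and hydrolyses the dioxolane in one operation, and both ketones deactivate the cyclobutane towards cationic opening.

**Step 20**
Reactants: 31 β-hydroxy ketone; 32 (E)-2-methylbut-2-enal
Product: 33 7-tigloyloxy-9-hydroxylongipinan-1-one (O9 anti to O7)
Conditions: 32 (excess), SmI2 (0.3 equiv), THF, −10 °C to rt
Reagents that add atoms: none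
Why: In this Evans–Tishchenko reduction the O7 hemiacetal of the enal transfers hydride to the O7 face of C9, which sets C9 anti to C7, installs the tiglate on O7 in the same event and leaves the unrelated C1 ketone untouched.

**Step 21**
Reactants: 33 9-ol; 34 3-methylbut-2-enoyl chloride
Product: 35 7-tigloyloxy-9-senecioyloxylongipinan-1-one (2,3-dihydro target)
Conditions: 34, DMAP (cat.), pyridine, 50 °C
Reagents that add atoms: none
Why: DMAP-catalysed acyl transfer reaches the hindered axial alcohol, and the weak base avoids vinylketene formation and hence deconjugation of the senecioate.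

**Step 22**
Reactants: 35 ketone
Product: 36 C1(OTMS)=C2 silyl enol ether
Conditions: TMSOTf, Et3N, CH2Cl2, 0 °C
Reagents that add atoms: trimethylsilyl triflate, C[Si](C)(C)OS(=O)(=O)C(F)(F)F
Why: Soft enolisation is regiospecific because C11 is a bridgehead (Bredt), and the ketone reacts far faster than the two enoates.

**Step 23**
Reactants: 36 silyl enol ether
Product: 37 target, (4R,5S,7R,9R,10R,11R)-7-tigloyloxy-9-senecioyloxylongipin-2-en-1-one
Conditions: Pd(OAc)2 (1 equiv), MeCN, rt
Reagents that add atoms: none
Why: In the Saegusa–Ito oxidation palladium binds C2 on the open H5 side, where H3 also lies, so syn β-hydride elimination gives the C2=C3 enone and erases the auxiliary C3 centre.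

**Compound list**
1 | cis-but-2-ene | C/C=C\C | starting material
2 | 3-methylbut-2-enal | CC(C)=CC=O | starting material
3 | (Z)-crotylpotassium | [K+].C/C=C\[CH2-] | intermediate
4 | potassium (Z)-crotyl(methoxy)bis(isopinocampheyl)borate | [K+].C/C=C\C[B-](OC)([C@H]1C[C@H]2C[C@@H]([C@@H]1C)C2(C)C)[C@H]1C[C@H]2C[C@@H]([C@@H]1C)C2(C)C | intermediate
5 | (Z)-crotylbis(isopinocampheyl)borane | C/C=C\CB([C@H]1C[C@H]2C[C@@H]([C@@H]1C)C2(C)C)[C@H]1C[C@H]2C[C@@H]([C@@H]1C)C2(C)C | intermediate
6 | bis(isopinocampheyl)borinic ester of 7 | C=C[C@H](C)[C@@H](OB([C@H]1C[C@H]2C[C@@H]([C@@H]1C)C2(C)C)[C@H]1C[C@H]2C[C@@H]([C@@H]1C)C2(C)C)C=C(C)C | intermediate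
7 | (3S,4R)-3,6-dimethylhepta-1,5-dien-4-ol | C=C[C@H](C)[C@@H](O)C=C(C)C | intermediate
8 | PMB ether of 7 | C=C[C@H](C)[C@@H](OCc1ccc(OC)cc1)C=C(C)C | intermediate
9 | B-alkyl-9-BBN adduct of 8 | B1(CC[C@H](C)[C@@H](OCc2ccc(OC)cc2)C=C(C)C)C2CCCC1CCC2 | intermediate
10 | (3S,4R)-4-(PMB-oxy)-3,6-dimethylhept-5-en-1-ol | OCC[C@H](C)[C@@H](OCc1ccc(OC)cc1)C=C(C)C | intermediate
11 | (3S,4R)-4-(PMB-oxy)-3,6-dimethylhept-5-enal | O=CC[C@H](C)[C@@H](OCc1ccc(OC)cc1)C=C(C)C | intermediate
12 | (R)-4-(tert-butyldimethylsilyloxy)cyclopent-2-en-1-one | O=C1C=C[C@H](O[Si](C)(C)C(C)(C)C)C1 | starting material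
13 | lithium C7=C11 enolate of trans-3-methyl-4-(TBS-oxy)cyclopentanone | [Li+].[O-]C1=C[C@@H](C)[C@H](O[Si](C)(C)C(C)(C)C)C1 | intermediate
14 | aldol adduct (C1 carbinol epimers) | O=C1C[C@@H](O[Si](C)(C)C(C)(C)C)[C@H](C)[C@H]1C(O)C[C@H](C)[C@@H](OCc1ccc(OC)cc1)C=C(C)C | intermediate
15 | 2-acylcyclopentanone (1,3-diketone) | O=C1C[C@@H](O[Si](C)(C)C(C)(C)C)[C@H](C)C1C(=O)C[C@H](C)[C@@H](OCc1ccc(OC)cc1)C=C(C)C | intermediate
16 | benzyl enol carbonate (key-step precursor) | O=C(OCc1ccccc1)OC1=C(C(=O)C[C@H](C)[C@@H](OCc2ccc(OC)cc2)C=C(C)C)[C@@H](C)[C@H](O[Si](C)(C)C(C)(C)C)C1 | intermediate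
17 | cyclobutane photoadduct | O=C(OCc1ccccc1)O[C@]12C[C@@H](O[Si](C)(C)C(C)(C)C)[C@H](C)[C@]13C(=O)C[C@H](C)[C@@H](OCc1ccc(OC)cc1)[C@@H]3C2(C)C | intermediate
18 | C7 cyclobutanol | O[C@]12C[C@@H](O[Si](C)(C)C(C)(C)C)[C@H](C)[C@]13C(=O)C[C@H](C)[C@@H](OCc1ccc(OC)cc1)[C@@H]3C2(C)C | intermediate
19 | cis-fused six–seven 1,7-dione (key-step product) | O=C1C[C@@H](O[Si](C)(C)C(C)(C)C)[C@H](C)[C@@H]3C(=O)C[C@H](C)[C@@H](OCc2ccc(OC)cc2)[C@@H]3C1(C)C | intermediate
20 | C1 ethylene ketal | O=C1C[C@@H](O[Si](C)(C)C(C)(C)C)[C@H](C)[C@@H]3C2(OCCO2)C[C@H](C)[C@@H](OCc2ccc(OC)cc2)[C@@H]3C1(C)C | intermediate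
21 | 9-hydroxy C7-ketone | O=C1C[C@@H](O)[C@H](C)[C@@H]3C2(OCCO2)C[C@H](C)[C@@H](OCc2ccc(OC)cc2)[C@@H]3C1(C)C | intermediate
22 | 9-acetoxy-7-ol | O[C@@H]1C[C@@H](OC(C)=O)[C@H](C)[C@@H]3C2(OCCO2)C[C@H](C)[C@@H](OCc2ccc(OC)cc2)[C@@H]3C1(C)C | intermediate
23 | 7-OTBS 9-acetate | CC(C)(C)[Si](C)(C)O[C@@H]1C[C@@H](OC(C)=O)[C@H](C)[C@@H]3C2(OCCO2)C[C@H](C)[C@@H](OCc2ccc(OC)cc2)[C@@H]3C1(C)C | intermediate
24 | 4-ol | CC(C)(C)[Si](C)(C)O[C@@H]1C[C@@H](OC(C)=O)[C@H](C)[C@@H]3C2(OCCO2)C[C@H](C)[C@@H](O)[C@@H]3C1(C)C | intermediate
25 | 4-tosylate | CC(C)(C)[Si](C)(C)O[C@@H]1C[C@@H](OC(C)=O)[C@H](C)[C@@H]3C2(OCCO2)C[C@H](C)[C@@H](OS(=O)(=O)c2ccc(C)cc2)[C@@H]3C1(C)C | intermediate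
26 | 9-ol tosylate | CC(C)(C)[Si](C)(C)O[C@@H]1C[C@@H](O)[C@H](C)[C@@H]3C2(OCCO2)C[C@H](C)[C@@H](OS(=O)(=O)c2ccc(C)cc2)[C@@H]3C1(C)C | intermediate
27 | C9 ketone tosylate | CC(C)(C)[Si](C)(C)O[C@@H]1CC(=O)[C@H](C)[C@@H]3C2(OCCO2)C[C@H](C)[C@@H](OS(=O)(=O)c2ccc(C)cc2)[C@@H]3C1(C)C | intermediate
28 | C9=C10 trimethylsilyl enol ether | CC(C)(C)[Si](C)(C)O[C@@H]1CC(O[Si](C)(C)C)=C(C)[C@@H]3C2(OCCO2)C[C@H](C)[C@@H](OS(=O)(=O)c2ccc(C)cc2)[C@@H]3C1(C)C | intermediate
29 | potassium C9=C10 enolate | [K+].CC(C)(C)[Si](C)(C)O[C@@H]1CC([O-])=C(C)[C@@H]3C2(OCCO2)C[C@H](C)[C@@H](OS(=O)(=O)c2ccc(C)cc2)[C@@H]3C1(C)C | intermediate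
30 | tricyclic C9 ketone (7-OTBS, C1 ketal) | CC(C)(C)[Si](C)(C)O[C@@H]1CC(=O)[C@@]2(C)[C@@H]3C4(OCCO4)C[C@H](C)[C@H]2[C@@H]3C1(C)C | intermediate
31 | 7-hydroxylongipinane-1,9-dione | O[C@@H]1CC(=O)[C@@]2(C)[C@@H]3C(=O)C[C@H](C)[C@H]2[C@@H]3C1(C)C | intermediate
32 | (E)-2-methylbut-2-enal | C/C=C(\C)C=O | starting material
33 | 7-tigloyloxy-9-hydroxylongipinan-1-one | C/C=C(\C)C(=O)O[C@@H]1C[C@@H](O)[C@@]2(C)[C@@H]3C(=O)C[C@H](C)[C@H]2[C@@H]3C1(C)C | intermediate
34 | 3-methylbut-2-enoyl chloride | CC(C)=CC(=O)Cl | starting material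
35 | 2,3-dihydro target | C/C=C(\C)C(=O)O[C@@H]1C[C@@H](OC(=O)C=C(C)C)[C@@]2(C)[C@@H]3C(=O)C[C@H](C)[C@H]2[C@@H]3C1(C)C | intermediate
36 | C1=C2 trimethylsilyl enol ether | C/C=C(\C)C(=O)O[C@@H]1C[C@@H](OC(=O)C=C(C)C)[C@@]2(C)[C@@H]3C(O[Si](C)(C)C)=C[C@H](C)[C@H]2[C@@H]3C1(C)C | intermediate
37 | CNP0257816.1 | C/C=C(\C)C(=O)O[C@@H]1C[C@@H](OC(=O)C=C(C)C)[C@@]2(C)[C@@H]3C(=O)C=C(C)[C@H]2[C@@H]3C1(C)C | target

**Total step count:** 23. **Longest linear sequence:** 23 steps (1 and 2 through to 37).

**Steps most likely to fail**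

**Step 18 (closure of C4–C10).**
- Proton transfer from product or from unreacted ketone may move the enolate to C8. From there, loss of the C7 silyloxy group or five-membered C8–C4 closure is faster than four-membered closure.
- Grob-type cleavage of C5–C11, which is anti-periplanar to the equatorial tosylate, may also outrun the hindered displacement.
- Fallback: it sets out from 27 and comes back at 31.
  - DBU in CH2Cl2 deliberately expels the C7 silyloxy group to give the C7=C8 enone tosylate F1. In F1, C8 is sp2 and C6 is quaternary, so C10–H is the only acidic position.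
  - KHMDS in THF then closes C4–C10 by α′-alkylation of the cross-conjugated enolate, giving the tricyclic enone ketal F2.
  - Copper-catalysed conjugate borylation (B2pin2, CuCl, NaOtBu, a chiral Josiphos-type bisphosphine, MeOH) gives the C7 pinacol boronate F3, with the ligand deciding between the two nearly equivalent faces.
  - NaBO3 oxidises F3 with retention to the C7-hydroxy C9-ketone ketal F4.
  - Aqueous HF removes the ketal to give 31.

**Step 8 (key step).**
- The hindered C6–C7 bond may close slowly, so the 1,4-biradical may revert or disproportionate by hydrogen transfer from a C6 methyl.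
- Face selectivity may erode because the C9 silyl ether lies on the attacked face.
- Ketonisation at C11 may drift towards the trans fusion.
- Fallback: it sets out from 15 and comes back at 19, and it makes no new compound F0.
  - The enol lock and the palladium step are given up, and diketone 15 is irradiated directly as its hydrogen-bonded enol (the classical de Mayo reaction).
  - A small hydroxyl then replaces the bulky carbonate on C7.
  - The cyclobutanol fragments as it forms, which makes the closure irreversible.
  - Addition through the other enol tautomer would require a strained bridged adduct.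
  - The PMB ether never meets hydrogen.

**Step 20 (Evans–Tishchenko with the enal).**
- Hemiacetal formation between the neopentyl C7 hydroxyl and a conjugated, α-branched aldehyde may be unfavourable.
- The trivalent-samarium alkoxide may trigger retro-aldol opening of ring C.
- Fallback: it sets out from 31 and comes back at 33.
  - Evans–Saksena reduction (Me4NBH(OAc)3, MeCN/AcOH, −20 °C) delivers hydride from O7 and gives the 7,9-anti diol F5 without touching C1.
  - One equivalent of tigloyl chloride with DMAP in pyridine at 0 °C should then acylate the equatorial C7 hydroxyl ahead of the axial C9 hydroxyl, which is flanked by the quaternary cyclobutane carbon.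

**Further compounds**
F0 | step 8 | none | none
F1 | step 18 | C7=C8 enone tosylate (C1 ketal) | C1=CC(=O)[C@H](C)[C@@H]3C2(OCCO2)C[C@H](C)[C@@H](OS(=O)(=O)c2ccc(C)cc2)[C@@H]3C1(C)C
F2 | step 18 | tricyclic C7=C8 enone ketal | C1=CC(=O)[C@@]2(C)[C@@H]3C4(OCCO4)C[C@H](C)[C@H]2[C@@H]3C1(C)C
F3 | step 18 | C7 pinacol boronate | CC1(C)OB(OC1(C)C)[C@@H]1CC(=O)[C@@]2(C)[C@@H]3C4(OCCO4)C[C@H](C)[C@H]2[C@@H]3C1(C)C
F4 | step 18 | C7-hydroxy C9-ketone C1-ketal | O[C@@H]1CC(=O)[C@@]2(C)[C@@H]3C4(OCCO4)C[C@H](C)[C@H]2[C@@H]3C1(C)C
F5 | step 20 | 7,9-anti-dihydroxylongipinan-1-one | O[C@@H]1C[C@@H](O)[C@@]2(C)[C@@H]3C(=O)C[C@H](C)[C@H]2[C@@H]3C1(C)C
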